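**Retrosynthetic overview**
1. Ring B is closed by forming the C3–C4 bond: homoprenyllithium adds across an (E)-propenyl group on ring A (making C11–C12 and the C11 centre), and the resulting C4 benzyllithium alkylates the tethered primary chloride at C3 (6-exo-tet).
2. Enabling feature: C4 sits directly on aromatic ring A, so the C4 carbanion is benzylic and fixes the regiochemistry of addition; C2 and C3 are plain CH2 groups; the oxygen at C8, peri to C1, forces the C1 CH2O group pseudoaxial and relays C1 to C4 (1,4-trans).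
3. Key-step precursor: ring A bearing (R)-CH(CH2OTBS)CH2CH2Cl at C8a (Cu-catalysed asymmetric SN2′ allylic arylation, then hydrozirconation–chlorination) and (E)-propenyl at C4a (Suzuki–Miyaura).
4. Ring A is bought intact as 3-bromo-5-hydroxybenzaldehyde (CHO becomes CO2H, OH becomes the C8 phenol, Br becomes the C4a–C4 bond, the C–H between Br and O becomes the C8a–C1 bond); only ring B is built.
5. Endgame: desilylation, acetylation, acid unmasking of aldehyde and phenol, Pinnick oxidation.

Key step: step 7

Assumption: the senses of induction are taken from the closest models ((−)-sparteine with (E)-β-alkylstyrenes for C11, NHC–Cu allylic arylation for C1); if either is opposite on this substrate, the other enantiomer of that chiral ligand is used and nothing else changes.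

Locants C1–C8a are those of the tetralin core of the target (C1 bears CH2OAc, C4 the side chain, C6 the CO2H, C8 the OH; C11 is the side-chain CH(CH3)).

Step 1
Reactants: 1 3-bromo-5-hydroxybenzaldehyde
Product: 2 3-bromo-5-(dimethoxymethyl)phenol
Conditions: HC(OMe)3, p-TsOH·H2O (cat.), MeOH, 25 °C; Et3N quench
Reagents that add atoms: trimethyl orthoformate, COC(OC)OC
Why: Acid-catalysed acetalisation with the orthoformate as water scavenger masks the aldehyde against the organometallic steps.

Step 2
Reactants: 2 3-bromo-5-(dimethoxymethyl)phenol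
Product: 3 1-bromo-3-(dimethoxymethyl)-5-(methoxymethoxy)benzene
Conditions: MOMCl, i-Pr2NEt, CH2Cl2, 0 → 25 °C
Reagents that add atoms: chloromethyl methyl ether, COCCl
Why: Base-mediated O-alkylation (MOM protection) gives an ether that tolerates organolithiums and activates the neighbouring ring C–H for metalation.

Step 3
Reactants: 4 (Z)-4-(tert-butyldimethylsilyloxy)but-2-en-1-ol
Product: 5 (Z)-(4-bromobut-2-enyloxy)(tert-butyl)dimethylsilane
Conditions: CBr4, PPh3, CH2Cl2, 0 °C
Reagents that add atoms: carbon tetrabromide, BrC(Br)(Br)Br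
Why: Appel bromination converts the primary allylic alcohol into the bromide under neutral conditions without touching the silyl ether or the alkene geometry.

Step 4
Reactants: 3 1-bromo-3-(dimethoxymethyl)-5-(methoxymethoxy)benzene; 5 (Z)-(4-bromobut-2-enyloxy)(tert-butyl)dimethylsilane
Product: 7 (R)-tert-butyl{2-[2-bromo-4-(dimethoxymethyl)-6-(methoxymethoxy)phenyl]but-3-enyloxy}dimethylsilane, via arylmagnesium chloride 6 (not isolated)
Conditions: TMPMgCl·LiCl, THF, 0 °C; then 5, CuCl (5 mol %), chiral C2-symmetric imidazolinium chloride (NHC precursor, 6 mol %), −78 → −30 °C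
Reagents that add atoms: none
Why: Directed magnesiation removes the most acidic ring proton (flanked by Br and OMOM), and Cu-catalysed enantioselective SN2′ allylic arylation forms the C8a–C1 bond, the chiral NHC–Cu complex selecting the alkene face so that C1 is formed as R.

Step 5
Reactants: 7 (R)-tert-butyl{2-[2-bromo-4-(dimethoxymethyl)-6-(methoxymethoxy)phenyl]but-3-enyloxy}dimethylsilane
Product: 9 (R)-tert-butyl{2-[2-bromo-4-(dimethoxymethyl)-6-(methoxymethoxy)phenyl]-4-chlorobutoxy}dimethylsilane, via alkylzirconocene chloride 8 (not isolated)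
Conditions: Cp2Zr(H)Cl, THF, 25 °C; then NCS, 0 °C
Reagents that add atoms: N-chlorosuccinimide, O=C1CCC(=O)N1Cl
Why: Hydrozirconation puts zirconium on the terminal carbon (anti-Markovnikov) and electrophilic chlorination of the C–Zr bond gives the primary chloride at C3, the C1 centre not being involved.

Step 6
Reactants: 9 (R)-tert-butyl{2-[2-bromo-4-(dimethoxymethyl)-6-(methoxymethoxy)phenyl]-4-chlorobutoxy}dimethylsilane; 10 (E)-prop-1-enylboronic acid
Product: 11 (R)-tert-butyl{4-chloro-2-[4-(dimethoxymethyl)-2-(methoxymethoxy)-6-((E)-prop-1-enyl)phenyl]butoxy}dimethylsilane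
Conditions: Pd(OAc)2 (3 mol %), SPhos (6 mol %), K3PO4, toluene/H2O, 80 °C
Reagents that add atoms: none
Why: Suzuki–Miyaura coupling at the hindered aryl bromide proceeds with retention of the E geometry, and the primary alkyl chloride is inert to this catalyst.

Step 7
Reactants: 11 (R)-tert-butyl{4-chloro-2-[4-(dimethoxymethyl)-2-(methoxymethoxy)-6-((E)-prop-1-enyl)phenyl]butoxy}dimethylsilane; 12 5-bromo-2-methylpent-2-ene
Product: 15 tert-butyl{[(1R,4S)-6-(dimethoxymethyl)-8-(methoxymethoxy)-4-((S)-6-methylhept-5-en-2-yl)-1,2,3,4-tetrahydronaphthalen-1-yl]methoxy}dimethylsilane, via homoprenyllithium 13 (not isolated), via benzyllithium adduct 14 (not isolated)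
Conditions: 12, lithium metal (1 % Na), pentane, 35 °C (gives 13, 2.5 equiv); (−)-sparteine (2.5 equiv), cumene, −15 °C; add 11, −15 → 20 °C; aq NH4Cl
Reagents that add atoms: none
Why: Proposed new method: the sparteine-bound primary alkyllithium 13 should add across the (E)-propenyl group of 11 with the alkyl group going to C11 and lithium to C4, since only this regiochemistry gives a benzyllithium stabilised by ring A; the closest known reaction types are the (−)-sparteine-mediated enantioselective intermolecular carbolithiation of (E)-β-alkylstyrenes and cinnamyl alcohols and the intramolecular alkylation of benzyllithiums by tethered alkyl halides, which have not been run in tandem on such a substrate. Benzyllithium 14 should then displace the primary chloride at C3 in a 6-exo-tet SN2 closure of ring B, forming the C3–C4 bond. C11 is set by reagent control, the chiral diamine on lithium differentiating the two alkene faces (sense as assumed above), with the C1 centre too remote to interfere. C4 is set by substrate control from C1: the benzyllithium is planar and configurationally labile, C3 must approach perpendicular to the arene plane through a boat-like transition state, and there the CH2OTBS group on C1 sits pseudoaxial and anti to the tether to avoid the peri (A(1,3)) clash with the OMOM group on C8, which puts the C1 and C4 substituents on opposite faces (1R gives 4S). The step needs chemoselectivity for carbolithiation over attack of 13 on the C–Cl bond, on silicon or on ring and benzylic C–H bonds, which the hydrocarbon solvent, the low temperature and the choice of a primary chloride should secure, and 6-exo closure is the only ring size open to the C4 anion. The product of imperfect face selection is the C11 epimer, a diastereomer that should be removable by chromatography.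

Step 8
Reactants: 15 tert-butyl{[(1R,4S)-6-(dimethoxymethyl)-8-(methoxymethoxy)-4-((S)-6-methylhept-5-en-2-yl)-1,2,3,4-tetrahydronaphthalen-1-yl]methoxy}dimethylsilane
Product: 16 [(1R,4S)-6-(dimethoxymethyl)-8-(methoxymethoxy)-4-((S)-6-methylhept-5-en-2-yl)-1,2,3,4-tetrahydronaphthalen-1-yl]methanol
Conditions: Bu4NF, THF, 25 °C
Reagents that add atoms: none
Why: Fluoride-mediated desilylation frees the primary alcohol while the dimethyl acetal and the MOM ether stay intact.

Step 9
Reactants: 16 [(1R,4S)-6-(dimethoxymethyl)-8-(methoxymethoxy)-4-((S)-6-methylhept-5-en-2-yl)-1,2,3,4-tetrahydronaphthalen-1-yl]methanol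
Product: 17 [(1R,4S)-6-(dimethoxymethyl)-8-(methoxymethoxy)-4-((S)-6-methylhept-5-en-2-yl)-1,2,3,4-tetrahydronaphthalen-1-yl]methyl acetate
Conditions: Ac2O, pyridine, DMAP (cat.), CH2Cl2, 0 → 25 °C
Reagents that add atoms: acetic anhydride, CC(=O)OC(C)=O
Why: DMAP-catalysed acylation of the only free hydroxyl installs the acetate of the target.

Step 10
Reactants: 17 [(1R,4S)-6-(dimethoxymethyl)-8-(methoxymethoxy)-4-((S)-6-methylhept-5-en-2-yl)-1,2,3,4-tetrahydronaphthalen-1-yl]methyl acetate
Product: 18 [(1R,4S)-6-formyl-8-hydroxy-4-((S)-6-methylhept-5-en-2-yl)-1,2,3,4-tetrahydronaphthalen-1-yl]methyl acetate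
Conditions: 2 M HCl (aq)/THF 1:3, 40 °C
Reagents that add atoms: water, O
Why: Acid-catalysed acetal hydrolysis should cleave the dimethyl acetal and the aryl MOM ether much faster than it hydrolyses the primary acetate or hydrates the trisubstituted alkene.

Step 11
Reactants: 18 [(1R,4S)-6-formyl-8-hydroxy-4-((S)-6-methylhept-5-en-2-yl)-1,2,3,4-tetrahydronaphthalen-1-yl]methyl acetate
Product: 19 (1R,4S)-1-(acetoxymethyl)-8-hydroxy-4-[(S)-6-methylhept-5-en-2-yl]-1,2,3,4-tetrahydronaphthalene-6-carboxylic acid (CNP0176615.1)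
Conditions: NaClO2, NaH2PO4, 2-methylbut-2-ene (excess), t-BuOH/H2O, 0 → 25 °C
Reagents that add atoms: sodium chlorite, [Na+].[O-]Cl=O
Why: Pinnick oxidation takes the aryl aldehyde to the acid, the alkene scavenger removing HOCl so that the phenol ring and the side-chain alkene are spared.

**Compound list**
1 | 3-bromo-5-hydroxybenzaldehyde | O=Cc1cc(O)cc(Br)c1 | starting material
2 | 3-bromo-5-(dimethoxymethyl)phenol | COC(OC)c1cc(O)cc(Br)c1 | intermediate
3 | 1-bromo-3-(dimethoxymethyl)-5-(methoxymethoxy)benzene | COCOc1cc(Br)cc(C(OC)OC)c1 | intermediate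
4 | (Z)-4-(tert-butyldimethylsilyloxy)but-2-en-1-ol | CC(C)(C)[Si](C)(C)OC/C=C\CO | starting material
5 | (Z)-(4-bromobut-2-enyloxy)(tert-butyl)dimethylsilane | CC(C)(C)[Si](C)(C)OC/C=C\CBr | intermediate
6 | [2-bromo-4-(dimethoxymethyl)-6-(methoxymethoxy)phenyl]magnesium chloride | COCOc1cc(C(OC)OC)cc(Br)c1[Mg]Cl | intermediate (not isolated)
7 | (R)-tert-butyl{2-[2-bromo-4-(dimethoxymethyl)-6-(methoxymethoxy)phenyl]but-3-enyloxy}dimethylsilane | C=C[C@@H](CO[Si](C)(C)C(C)(C)C)c1c(Br)cc(C(OC)OC)cc1OCOC | intermediate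
8 | {(R)-3-[2-bromo-4-(dimethoxymethyl)-6-(methoxymethoxy)phenyl]-4-(tert-butyldimethylsilyloxy)butyl}bis(cyclopentadienyl)zirconium chloride | CC(C)(C)[Si](C)(C)OC[C@@H](c1c(Br)cc(C(OC)OC)cc1OCOC)CC[Zr](Cl)(C1C=CC=C1)C1C=CC=C1 | intermediate (not isolated)
9 | (R)-tert-butyl{2-[2-bromo-4-(dimethoxymethyl)-6-(methoxymethoxy)phenyl]-4-chlorobutoxy}dimethylsilane | CC(C)(C)[Si](C)(C)OC[C@@H](c1c(Br)cc(C(OC)OC)cc1OCOC)CCCl | intermediate
10 | (E)-prop-1-enylboronic acid | C/C=C/B(O)O | starting material
11 | (R)-tert-butyl{4-chloro-2-[4-(dimethoxymethyl)-2-(methoxymethoxy)-6-((E)-prop-1-enyl)phenyl]butoxy}dimethylsilane | CC(C)(C)[Si](C)(C)OC[C@@H](c1c(/C=C/C)cc(C(OC)OC)cc1OCOC)CCCl | intermediate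
12 | 5-bromo-2-methylpent-2-ene | CC(C)=CCCBr | starting material
13 | (4-methylpent-3-enyl)lithium | [Li]CCC=C(C)C | intermediate (not isolated)
14 | benzyllithium adduct of 13 and 11: lithium on the benzylic carbon (configurationally labile), (S)-CH(CH3)(homoprenyl) next to it, (R)-chloroalkyl arm unchanged | CC(C)(C)[Si](C)(C)OC[C@@H](c1c(C([Li])[C@@H](C)CCC=C(C)C)cc(C(OC)OC)cc1OCOC)CCCl | intermediate (not isolated)
15 | tert-butyl{[(1R,4S)-6-(dimethoxymethyl)-8-(methoxymethoxy)-4-((S)-6-methylhept-5-en-2-yl)-1,2,3,4-tetrahydronaphthalen-1-yl]methoxy}dimethylsilane | CC(C)(C)[Si](C)(C)OC[C@@H]1CC[C@@H]([C@@H](C)CCC=C(C)C)c2cc(C(OC)OC)cc(OCOC)c21 | intermediate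
16 | [(1R,4S)-6-(dimethoxymethyl)-8-(methoxymethoxy)-4-((S)-6-methylhept-5-en-2-yl)-1,2,3,4-tetrahydronaphthalen-1-yl]methanol | OC[C@@H]1CC[C@@H]([C@@H](C)CCC=C(C)C)c2cc(C(OC)OC)cc(OCOC)c21 | intermediate
17 | [(1R,4S)-6-(dimethoxymethyl)-8-(methoxymethoxy)-4-((S)-6-methylhept-5-en-2-yl)-1,2,3,4-tetrahydronaphthalen-1-yl]methyl acetate | CC(=O)OC[C@@H]1CC[C@@H]([C@@H](C)CCC=C(C)C)c2cc(C(OC)OC)cc(OCOC)c21 | intermediate
18 | [(1R,4S)-6-formyl-8-hydroxy-4-((S)-6-methylhept-5-en-2-yl)-1,2,3,4-tetrahydronaphthalen-1-yl]methyl acetate | CC(=O)OC[C@@H]1CC[C@@H]([C@@H](C)CCC=C(C)C)c2cc(C=O)cc(O)c21 | intermediate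
19 | (1R,4S)-1-(acetoxymethyl)-8-hydroxy-4-[(S)-6-methylhept-5-en-2-yl]-1,2,3,4-tetrahydronaphthalene-6-carboxylic acid | CC(=O)OC[C@@H]1CC[C@@H]([C@@H](C)CCC=C(C)C)c2cc(C(=O)O)cc(O)c21 | target

**Step count**
Total steps: 11. Longest linear sequence: 10 steps (steps 1, 2, 4–11); step 3 is a one-step side branch.

**Steps most likely to fail**

Step 7 (proposed new method). What may go wrong: metalation of ring or benzylic C–H bonds or attack on the chloride may outrun the intermolecular carbolithiation; the alkene faces may be poorly differentiated; or the benzyllithium may be protonated before it closes the ring. The fallback uses known reactions and sets out from 9. Pd-catalysed formylation of the aryl bromide (Pd(OAc)2, di(1-adamantyl)-n-butylphosphine, CO/H2, TMEDA, toluene, 100 °C) should give the (R)-aldehyde F1. Brown crotylboration with the enantiomer of (E)-crotyldiisopinocampheylborane that delivers the (S) methyl-bearing centre should give the anti homoallylic alcohol F2, so that C11 comes from reagent control. Hydroboration of the vinyl group with 9-BBN and B-alkyl Suzuki–Miyaura coupling with 1-bromo-2-methylprop-1-ene (PdCl2(dppf), K3PO4, THF/H2O) completes the side chain in alcohol F3. N-(phenylseleno)phthalimide and n-Bu3P convert the benzylic alcohol into the benzylic phenyl selenide F4, whose configuration at the selenium-bearing carbon does not matter. Selenium–lithium exchange with n-BuLi (THF, −78 °C) then generates benzyllithium 14 by a documented route, and its 6-exo-tet alkylation returns to the main route at 15.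

Step 4. What may go wrong: magnesiation at another ring position, SN2 instead of SN2′ attack by the doubly ortho-substituted aryl nucleophile, or low enantioselectivity. The fallback sets out from 3 and moves the stereochemical burden to a reduction and a [3,3] shift. Magnesiation (TMPMgCl·LiCl) and a DMF quench give aldehyde F5, and Wittig reaction with 1-(triphenylphosphoranylidene)propan-2-one gives the (E)-enone F6. Corey–Bakshi–Shibata reduction with the (R)-methyl oxazaborolidine and BH3·SMe2 should give the (S)-allylic alcohol F7. Eschenmoser–Claisen rearrangement (N,N-dimethylacetamide dimethyl acetal, xylene, 140 °C) through a chair transition state with the methyl group equatorial transfers this centre to C1 in the (S,E)-amide F8. LiEt3BH reduces the amide to alcohol F9, and NCS/PPh3 gives chloride F10. Ozonolysis with NaBH4 work-up cuts the propenyl group down to the hydroxymethyl group of (R)-alcohol F11. Silylation (TBSCl, imidazole) returns to the main route at 9, so steps 3 to 5 are not needed.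

Step 10. What may go wrong: loss of the primary acetate, or acid-promoted hydration of the trisubstituted alkene, while the aryl MOM ether is being cleaved. The fallback sets out from 15 and puts the acetate on last. Aqueous HCl in THF (50 °C) removes the silyl ether, the MOM ether and the acetal together to give the hydroxy-aldehyde F12. Pinnick oxidation gives the dihydroxy acid F13. Ac2O/pyridine acetylates both hydroxyls to give diacetate F14 after aqueous work-up. Selective cleavage of the phenolic acetate (NH4OAc, MeOH/H2O, 25 °C) then gives 19 directly.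

Further compounds
F1 | step 7 | (R)-2-[4-chloro-1-(tert-butyldimethylsilyloxy)butan-2-yl]-5-(dimethoxymethyl)-3-(methoxymethoxy)benzaldehyde | CC(C)(C)[Si](C)(C)OC[C@@H](c1c(C=O)cc(C(OC)OC)cc1OCOC)CCCl
F2 | step 7 | (1S,2S)-1-{2-[(R)-4-chloro-1-(tert-butyldimethylsilyloxy)butan-2-yl]-5-(dimethoxymethyl)-3-(methoxymethoxy)phenyl}-2-methylbut-3-en-1-ol (anti) | CC(C)(C)[Si](C)(C)OC[C@@H](c1c([C@@H](O)[C@@H](C)C=C)cc(C(OC)OC)cc1OCOC)CCCl
F3 | step 7 | (1S,2S)-1-{2-[(R)-4-chloro-1-(tert-butyldimethylsilyloxy)butan-2-yl]-5-(dimethoxymethyl)-3-(methoxymethoxy)phenyl}-2,6-dimethylhept-5-en-1-ol | CC(C)(C)[Si](C)(C)OC[C@@H](c1c([C@@H](O)[C@@H](C)CCC=C(C)C)cc(C(OC)OC)cc1OCOC)CCCl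
F4 | step 7 | benzylic phenyl selenide of F3: SePh in place of OH, either configuration at that carbon, (2S) side-chain centre and (R) chloroalkyl arm unchanged | CC(C)(C)[Si](C)(C)OC[C@@H](c1c(C([Se]c2ccccc2)[C@@H](C)CCC=C(C)C)cc(C(OC)OC)cc1OCOC)CCCl
F5 | step 4 | 2-bromo-4-(dimethoxymethyl)-6-(methoxymethoxy)benzaldehyde | COCOc1cc(C(OC)OC)cc(Br)c1C=O
F6 | step 4 | (E)-4-[2-bromo-4-(dimethoxymethyl)-6-(methoxymethoxy)phenyl]but-3-en-2-one | COCOc1cc(C(OC)OC)cc(Br)c1/C=C/C(C)=O
F7 | step 4 | (S,E)-4-[2-bromo-4-(dimethoxymethyl)-6-(methoxymethoxy)phenyl]but-3-en-2-ol | COCOc1cc(C(OC)OC)cc(Br)c1/C=C/[C@H](C)O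
F8 | step 4 | (S,E)-3-[2-bromo-4-(dimethoxymethyl)-6-(methoxymethoxy)phenyl]-N,N-dimethylhex-4-enamide | C/C=C/[C@@H](c1c(Br)cc(C(OC)OC)cc1OCOC)CC(=O)N(C)C
F9 | step 4 | (S,E)-3-[2-bromo-4-(dimethoxymethyl)-6-(methoxymethoxy)phenyl]hex-4-en-1-ol | C/C=C/[C@@H](c1c(Br)cc(C(OC)OC)cc1OCOC)CCO
F10 | step 4 | 1-bromo-2-[(S,E)-1-chlorohex-4-en-3-yl]-5-(dimethoxymethyl)-3-(methoxymethoxy)benzene | C/C=C/[C@@H](c1c(Br)cc(C(OC)OC)cc1OCOC)CCCl
F11 | step 4 | (R)-2-[2-bromo-4-(dimethoxymethyl)-6-(methoxymethoxy)phenyl]-4-chlorobutan-1-ol | OC[C@@H](c1c(Br)cc(C(OC)OC)cc1OCOC)CCCl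
F12 | step 10 | (5S,8R)-4-hydroxy-8-(hydroxymethyl)-5-[(S)-6-methylhept-5-en-2-yl]-5,6,7,8-tetrahydronaphthalene-2-carbaldehyde | OC[C@@H]1CC[C@@H]([C@@H](C)CCC=C(C)C)c2cc(C=O)cc(O)c21
F13 | step 10 | (1R,4S)-8-hydroxy-1-(hydroxymethyl)-4-[(S)-6-methylhept-5-en-2-yl]-1,2,3,4-tetrahydronaphthalene-6-carboxylic acid | OC[C@@H]1CC[C@@H]([C@@H](C)CCC=C(C)C)c2cc(C(=O)O)cc(O)c21
F14 | step 10 | (1R,4S)-8-acetoxy-1-(acetoxymethyl)-4-[(S)-6-methylhept-5-en-2-yl]-1,2,3,4-tetrahydronaphthalene-6-carboxylic acid | CC(=O)OC[C@@H]1CC[C@@H]([C@@H](C)CCC=C(C)C)c2cc(C(=O)O)cc(OC(C)=O)c21
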